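## Retrosynthetic overview
1. Target 27 comes from the cis hexa-MOM ether 26 by global deprotection. C2 (aroyl cis to the C1 aryl) comes from kinetic protonation of the dienolate of trans-24.
2. 24 comes from alkenyl triflate 23 by a palladium-catalysed enantioselective C–H alkenylation (C4–C4a). It selects one of two identical aryl groups on C1, closes the only ring that is built, and sets C1.
3. 23 comes from 1,4-diketone 21 (C4 from a formate). 21 comes from benzhydrol 11 and silyl enol ether 19 (C1–C2 bond).
4. 11 comes from aldehyde 7 and aryl bromide 9, both made from phenol 5 and thus from catechol 1. 19 comes from 4-bromophenol 12 and succinyl chloride 14.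
5. Ring order: the four benzene rings arrive with the starting materials. Ring B (the carbocycle of the dihydronaphthalene) is the only ring formed, in step 14.

Assumption: the SMILES is read as the cis-(1R,2R) isomer, and the route is written for the ligand enantiomer that gives 1R in step 14 (one calibration run settles the choice). Locants C1–C8a are those of the dihydronaphthalene core of 27, and primed locants belong to the aryl group on C1.

## Route

Step 1
Reactants: 1 catechol
Product: 2 1,2-bis(methoxymethoxy)benzene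
Conditions: NaH (2.3 equiv), MOMCl (2.3 equiv), DMF, 0 °C to rt
Reagents that add atoms: chloromethyl methyl ether (MOMCl), COCCl
Why: Double Williamson-type O-alkylation (MOM protection); the acetals survive all later bases and organometallics, direct the lithiation of step 2 and leave together in step 16.

Step 2
Reactants: 2 1,2-bis(methoxymethoxy)benzene
Product: 5 2,3-bis(methoxymethoxy)phenol, via aryllithium 3 (not isolated), via dimethyl arylboronate 4 (not isolated)
Conditions: n-BuLi, TMEDA, THF, 0 °C; B(OMe)3, −78 °C to rt; AcOH, 30% H2O2, 0 °C to rt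
Reagents that add atoms: hydrogen peroxide, OO
Why: Directed ortho-metalation beside an OMOM group (both ortho sites are equivalent), borylation and peroxide oxidation (1,2-aryl shift from boron to oxygen) put in the third oxygen next to the protected catechol.

Step 3
Reactants: 5 2,3-bis(methoxymethoxy)phenol
Product: 6 2-hydroxy-3,4-bis(methoxymethoxy)benzaldehyde
Conditions: MgCl2, Et3N, (CH2O)n, MeCN, reflux
Reagents that add atoms: formaldehyde (as paraformaldehyde), C=O
Why: Casnati–Skattebøl ortho-formylation: the magnesium phenoxide delivers formaldehyde only to the ortho position and just one ortho site is free, so the carbon that becomes C1 lands next to the free OH.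

Step 4
Reactants: 6 2-hydroxy-3,4-bis(methoxymethoxy)benzaldehyde
Product: 7 2-methoxy-3,4-bis(methoxymethoxy)benzaldehyde
Conditions: MeI, K2CO3, DMF, rt
Reagents that add atoms: iodomethane, CI
Why: Williamson methylation of the only free phenol fixes the 2-methoxy group of the target.

Step 5
Reactants: 5 2,3-bis(methoxymethoxy)phenol
Product: 8 6-bromo-2,3-bis(methoxymethoxy)phenol
Conditions: NBS (1.0 equiv), i-Pr2NH (10 mol %), CH2Cl2, 0 °C
Reagents that add atoms: N-bromosuccinimide, O=C1CCC(=O)N1Br
Why: Amine-catalysed NBS bromination of phenols is ortho-selective (the N-bromoamine is delivered through hydrogen bonding to the OH) and C6 is the only free ortho position, so bromine ends up next to the future OMe.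

Step 6
Reactants: 8 6-bromo-2,3-bis(methoxymethoxy)phenol
Product: 9 1-bromo-2-methoxy-3,4-bis(methoxymethoxy)benzene
Conditions: MeI, K2CO3, DMF, rt
Reagents that add atoms: iodomethane, CI
Why: Williamson methylation as in step 4 gives the aryl bromide that carries the halogen ortho to OMe.

Step 7
Reactants: 9 1-bromo-2-methoxy-3,4-bis(methoxymethoxy)benzene; 7 2-methoxy-3,4-bis(methoxymethoxy)benzaldehyde
Product: 11 bis[2-methoxy-3,4-bis(methoxymethoxy)phenyl]methanol, via aryllithium 10 (not isolated)
Conditions: n-BuLi, THF, −78 °C; then 7, −78 °C to 0 °C; H2O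
Reagents that add atoms: none
Why: Bromine–lithium exchange outruns any MOM-directed deprotonation at −78 °C and the aryllithium adds 1,2 to the aldehyde; the carbinol carbon (future C1) carries two identical aryl groups and is not yet stereogenic.

Step 8
Reactants: 12 4-bromophenol
Product: 13 1-bromo-4-(methoxymethoxy)benzene
Conditions: NaH, MOMCl, DMF, 0 °C to rt
Reagents that add atoms: chloromethyl methyl ether (MOMCl), COCCl
Why: Williamson-type MOM protection makes the phenol compatible with Grignard formation and uses the same protecting group as the catechols.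

Step 9
Reactants: 14 succinyl chloride
Product: 15 N,N'-dimethoxy-N,N'-dimethylbutanediamide
Conditions: MeNH(OMe)·HCl (2.1 equiv), pyridine (4.4 equiv), CH2Cl2, 0 °C to rt
Reagents that add atoms: N,O-dimethylhydroxylamine hydrochloride, CNOC.Cl
Why: Schotten–Baumann-type acylation gives the bis-Weinreb amide, which stops aryl-metal addition at the ketone stage.

Step 10
Reactants: 13 1-bromo-4-(methoxymethoxy)benzene (2.3 equiv); 15 N,N'-dimethoxy-N,N'-dimethylbutanediamide
Product: 17 1,4-bis[4-(methoxymethoxy)phenyl]butane-1,4-dione, via aryl Grignard reagent 16 (not isolated)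
Conditions: Mg turnings, THF, 40 °C; then 15, 0 °C to rt; H2O
Reagents that add atoms: none
Why: Weinreb ketone synthesis: two stable magnesium chelates collapse only on work-up, so the symmetric 1,4-diketone (C2, C3 and both carbonyl carbons) forms without over-addition.

Step 11
Reactants: 17 1,4-bis[4-(methoxymethoxy)phenyl]butane-1,4-dione
Product: 19 (Z)-1,4-bis[4-(methoxymethoxy)phenyl]-4-(trimethylsilyloxy)but-3-en-1-one, via lithium mono-enolate 18 (not isolated)
Conditions: LiN(SiMe3)2 (1.0 equiv), THF, −78 °C; TMSCl, −78 °C to 0 °C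
Reagents that add atoms: chlorotrimethylsilane, C[Si](C)(C)Cl
Why: Kinetic mono-enolisation and O-silylation (silyl enol ether formation) turn one ketone into a neutral carbon nucleophile; the Z/E ratio is of no consequence.

Step 12
Reactants: 11 bis[2-methoxy-3,4-bis(methoxymethoxy)phenyl]methanol; 19 (Z)-1,4-bis[4-(methoxymethoxy)phenyl]-4-(trimethylsilyloxy)but-3-en-1-one
Product: 21 rac-2-{bis[2-methoxy-3,4-bis(methoxymethoxy)phenyl]methyl}-1,4-bis[4-(methoxymethoxy)phenyl]butane-1,4-dione, via benzhydrylium ion 20 (not isolated)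
Conditions: Sc(OTf)3 (2 mol %), CH2Cl2, −40 °C to 0 °C
Reagents that add atoms: none
Why: Lewis-acid-catalysed SN1 (Mukaiyama-type) alkylation: the alkoxy-stabilised benzhydrylium ion forms under catalysis mild enough to spare the MOM acetals and is captured at carbon by the silyl enol ether to form C1–C2; C2 is formed racemic and is corrected in step 15.

Step 13
Reactants: 21 rac-2-{bis[2-methoxy-3,4-bis(methoxymethoxy)phenyl]methyl}-1,4-bis[4-(methoxymethoxy)phenyl]butane-1,4-dione
Product: 23 (1E)-2,3-bis[4-(methoxymethoxy)benzoyl]-4,4-bis[2-methoxy-3,4-bis(methoxymethoxy)phenyl]but-1-en-1-yl trifluoromethanesulfonate (racemic at the C2 carbon), via potassium formyl enolate 22 (not isolated)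
Conditions: KN(SiMe3)2, THF, −78 °C; HCO2CH2CF3, −78 °C to −20 °C; 18-crown-6, DMPU, Comins' reagent, −78 °C to 0 °C
Reagents that add atoms: 2,2,2-trifluoroethyl formate, O=COCC(F)(F)F; N-(5-chloropyridin-2-yl)bis(trifluoromethanesulfonimide) (Comins' reagent), FC(F)(F)S(=O)(=O)N(c1ccc(Cl)cn1)S(=O)(=O)C(F)(F)F
Why: Claisen-type formylation takes place at the only methylene (C3) because only there a stabilised β-ketoaldehyde enolate results, and this enolate is O-triflated in situ without ever being protonated (the free formyl diketone would close to a furan), the crown-ether-separated potassium enolate reacting in its extended form to give the E isomer with OTf cis to the C2 arm.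

Step 14
Reactants: 23 (1E)-2,3-bis[4-(methoxymethoxy)benzoyl]-4,4-bis[2-methoxy-3,4-bis(methoxymethoxy)phenyl]but-1-en-1-yl trifluoromethanesulfonate
Product: 24 trans-(1R,2S)-2,3-bis[4-(methoxymethoxy)benzoyl]-8-methoxy-1-[2-methoxy-3,4-bis(methoxymethoxy)phenyl]-6,7-bis(methoxymethoxy)-1,2-dihydronaphthalene
Conditions: Pd(dba)2 (5 mol %), TADDOL-derived P-NMe2 phosphoramidite (11 mol %) of the handedness that delivers (1R,2S)-24, CsOPiv (30 mol %), NaHCO3 (2 equiv), 4 Å MS, DMA, 40 °C, Ar
Reagents that add atoms: none
Why: Proposed new method: enantioselective desymmetrising intramolecular C–H alkenylation, in which zerovalent palladium adds oxidatively to the E-alkenyl triflate to give a cationic, electrophilic alkenylpalladium held cis to the benzhydryl arm, pivalate-assisted concerted metalation–deprotonation then takes one of the two diastereotopic electron-rich aryl rings at its only free ortho C–H (C6', the other ortho site carries OMe) through a seven-membered palladacycle whose chiral phosphoramidite pocket fixes C1 as R, and reductive elimination forms C4–C4a and closes ring B; C2–H is labile under the carboxylate buffer so both enantiomers of 23 funnel to the more stable trans product (any cis epimer is carried along because C2 is reset in step 15), while the weak insoluble base, the low temperature and the small monodentate ligand disfavour enolate O-vinylation to a furan and attack on the electron-poor aroyl rings; the closest known reaction type is the zerovalent-palladium-catalysed enantioselective C–H arylation or alkenylation that desymmetrises gem-diaryl units (aryl bromides to dihydrophenanthridines, alkenyl triflates to indanes), which has not been shown for β-triflyloxy enones, all-carbon tethers or 1-aryl-1,2-dihydronaphthalenes.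

Step 15
Reactants: 24 trans-(1R,2S)-2,3-bis[4-(methoxymethoxy)benzoyl]-8-methoxy-1-[2-methoxy-3,4-bis(methoxymethoxy)phenyl]-6,7-bis(methoxymethoxy)-1,2-dihydronaphthalene
Product: 26 cis-(1R,2R)-2,3-bis[4-(methoxymethoxy)benzoyl]-8-methoxy-1-[2-methoxy-3,4-bis(methoxymethoxy)phenyl]-6,7-bis(methoxymethoxy)-1,2-dihydronaphthalene, via potassium dienolate 25 (not isolated)
Conditions: KN(SiMe3)2 (1.05 equiv), THF, −78 °C, Ar; cannulate into pivalic acid (5 equiv), THF, −78 °C
Reagents that add atoms: none
Why: Kinetic protonation of an enolate: in dienolate 25 allylic strain with the exocyclic enolate and the peri 8-OMe force the C1 aryl group pseudoaxial so that it shields one face of C2, and the bulky acid delivers the proton irreversibly at −78 °C from the opposite face (alpha, not gamma), which places H trans and the aroyl group cis to the aryl group and sets C2 as R.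

Step 16
Reactants: 26 cis-(1R,2R)-2,3-bis[4-(methoxymethoxy)benzoyl]-8-methoxy-1-[2-methoxy-3,4-bis(methoxymethoxy)phenyl]-6,7-bis(methoxymethoxy)-1,2-dihydronaphthalene
Product: 27 cis-(1R,2R)-2,3-bis(4-hydroxybenzoyl)-1-(3,4-dihydroxy-2-methoxyphenyl)-8-methoxy-1,2-dihydronaphthalene-6,7-diol (CNP0335881.1)
Conditions: HCl (2 M in MeOH), THF, degassed, 0 °C to 20 °C
Reagents that add atoms: none
Why: Acid-catalysed transacetalisation of the six MOM ethers to dimethoxymethane under cold, dilute, oxygen-free conditions, where acid enolisation of the hindered C2 ketone is much slower than acetal cleavage, so both stereocentres are kept.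

## Compound list
1 | catechol | Oc1ccccc1O | starting material
2 | 1,2-bis(methoxymethoxy)benzene | COCOc1ccccc1OCOC | intermediate
3 | 2,3-bis(methoxymethoxy)phenyllithium | [Li]c1cccc(OCOC)c1OCOC | intermediate (not isolated)
4 | dimethyl 2,3-bis(methoxymethoxy)phenylboronate | COB(OC)c1cccc(OCOC)c1OCOC | intermediate (not isolated)
5 | 2,3-bis(methoxymethoxy)phenol | Oc1cccc(OCOC)c1OCOC | intermediate
6 | 2-hydroxy-3,4-bis(methoxymethoxy)benzaldehyde | O=Cc1ccc(OCOC)c(OCOC)c1O | intermediate
7 | 2-methoxy-3,4-bis(methoxymethoxy)benzaldehyde | O=Cc1ccc(OCOC)c(OCOC)c1OC | intermediate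
8 | 6-bromo-2,3-bis(methoxymethoxy)phenol | Oc1c(Br)ccc(OCOC)c1OCOC | intermediate
9 | 1-bromo-2-methoxy-3,4-bis(methoxymethoxy)benzene | COc1c(Br)ccc(OCOC)c1OCOC | intermediate
10 | 2-methoxy-3,4-bis(methoxymethoxy)phenyllithium | COc1c([Li])ccc(OCOC)c1OCOC | intermediate (not isolated)
11 | bis[2-methoxy-3,4-bis(methoxymethoxy)phenyl]methanol | OC(c1ccc(OCOC)c(OCOC)c1OC)c1ccc(OCOC)c(OCOC)c1OC | intermediate
12 | 4-bromophenol | Oc1ccc(Br)cc1 | starting material
13 | 1-bromo-4-(methoxymethoxy)benzene | COCOc1ccc(Br)cc1 | intermediate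
14 | succinyl chloride | O=C(Cl)CCC(=O)Cl | starting material
15 | N,N'-dimethoxy-N,N'-dimethylbutanediamide | CON(C)C(=O)CCC(=O)N(C)OC | intermediate
16 | 4-(methoxymethoxy)phenylmagnesium bromide | COCOc1ccc([Mg]Br)cc1 | intermediate (not isolated)
17 | 1,4-bis[4-(methoxymethoxy)phenyl]butane-1,4-dione | COCOc1ccc(cc1)C(=O)CCC(=O)c1ccc(OCOC)cc1 | intermediate
18 | lithium (Z)-mono-enolate of 17 | [Li+].[O-]/C(c1ccc(OCOC)cc1)=C\CC(=O)c1ccc(OCOC)cc1 | intermediate (not isolated)
19 | (Z)-1,4-bis[4-(methoxymethoxy)phenyl]-4-(trimethylsilyloxy)but-3-en-1-one | C[Si](C)(C)O/C(c1ccc(OCOC)cc1)=C\CC(=O)c1ccc(OCOC)cc1 | intermediate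
20 | bis[2-methoxy-3,4-bis(methoxymethoxy)phenyl]methylium ion | [CH+](c1ccc(OCOC)c(OCOC)c1OC)c1ccc(OCOC)c(OCOC)c1OC | intermediate (not isolated)
21 | rac-2-{bis[2-methoxy-3,4-bis(methoxymethoxy)phenyl]methyl}-1,4-bis[4-(methoxymethoxy)phenyl]butane-1,4-dione | O=C(CC(C(=O)c1ccc(OCOC)cc1)C(c1ccc(OCOC)c(OCOC)c1OC)c1ccc(OCOC)c(OCOC)c1OC)c1ccc(OCOC)cc1 | intermediate
22 | potassium (E)-enolate of the 3-formyl derivative of 21 (racemic at C2) | [K+].[O-]/C=C(/C(=O)c1ccc(OCOC)cc1)C(C(=O)c1ccc(OCOC)cc1)C(c1ccc(OCOC)c(OCOC)c1OC)c1ccc(OCOC)c(OCOC)c1OC | intermediate (not isolated)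
23 | (1E)-2,3-bis[4-(methoxymethoxy)benzoyl]-4,4-bis[2-methoxy-3,4-bis(methoxymethoxy)phenyl]but-1-en-1-yl trifluoromethanesulfonate (racemic at C2) | FC(F)(F)S(=O)(=O)O/C=C(/C(=O)c1ccc(OCOC)cc1)C(C(=O)c1ccc(OCOC)cc1)C(c1ccc(OCOC)c(OCOC)c1OC)c1ccc(OCOC)c(OCOC)c1OC | intermediate
24 | trans-(1R,2S) hexa-MOM ether of the dihydronaphthalene | COc1c([C@@H]2c3c(cc(OCOC)c(OCOC)c3OC)C=C(C(=O)c3ccc(OCOC)cc3)[C@H]2C(=O)c2ccc(OCOC)cc2)ccc(OCOC)c1OCOC | intermediate
25 | potassium dienolate of 24 (C1 configuration unchanged, C2 planar) | [K+].COc1c([C@@H]2c3c(cc(OCOC)c(OCOC)c3OC)C=C(C(=O)c3ccc(OCOC)cc3)C2=C([O-])c2ccc(OCOC)cc2)ccc(OCOC)c1OCOC | intermediate (not isolated)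
26 | cis-(1R,2R) hexa-MOM ether of the dihydronaphthalene | COc1c([C@@H]2c3c(cc(OCOC)c(OCOC)c3OC)C=C(C(=O)c3ccc(OCOC)cc3)[C@@H]2C(=O)c2ccc(OCOC)cc2)ccc(OCOC)c1OCOC | intermediate
27 | cis-(1R,2R)-2,3-bis(4-hydroxybenzoyl)-1-(3,4-dihydroxy-2-methoxyphenyl)-8-methoxy-1,2-dihydronaphthalene-6,7-diol | COc1c([C@@H]2c3c(cc(O)c(O)c3OC)C=C(C(=O)c3ccc(O)cc3)[C@@H]2C(=O)c2ccc(O)cc2)ccc(O)c1O | target

## Step count
Total step count: 16.
Longest linear sequence: 10 steps (1, 2, 3, 4, 7, 12, 13, 14, 15, 16). The path through steps 5 and 6 is equally long.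

## Three steps most likely to fail

**Step 14 (the new C–H alkenylation).** Four failure modes are foreseeable:
- O-vinylation of the C2 enolate to a furan
- C–H activation of an aroyl ring
- E/Z scrambling of the alkenylpalladium
- low enantioselectivity

The fallback uses known chemistry, sets out from 21 and comes back at 24. Diketone 21 is α-methylenated at C3 by a Mannich/elimination sequence ((CH2O)n, i-Pr2NH·CF3CO2H, THF, reflux) to the α-methylene diketone F1. An intramolecular Fujiwara–Moritani (oxidative Heck) cyclisation of the electron-rich arene then closes the same C4–C4a bond. It uses divalent palladium under base-free, mildly acidic conditions (Pd(OAc)2, ethyl nicotinate, benzoquinone, NaOAc, t-AmOH/AcOH, 80 °C) and is stopped before over-oxidation to the naphthalene. There is no chiral control, so the product is racemic trans material, that is 24 together with its (1S,2R) enantiomer F2. Preparative chiral SFC delivers 24.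

**Step 15 (kinetic protonation).** O-protonation followed by unselective ketonisation, or proton exchange during the quench, may give mostly the trans isomer. The fallback sets out from 24 and comes back at 26. Dienolate 25 is trapped with TMSCl to give the isolable trimethylsilyl dienol ether F3. This is protonated catalytically under reagent control with a chiral BINOL-derived N-triflyl thiophosphoramide (5 mol %) and phenol (1.1 equiv) as the stoichiometric proton source in toluene. The catalyst antipode is chosen to reinforce the substrate bias, and the product is 26.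

**Step 16 (global deprotection).** The acid may epimerise the labile C2 centre back to trans, and the free catechols may oxidise. The fallback changes the protecting-group plan so that the last step is a buffered fluoride cleavage. It sets out from 24 and comes back at 27.
- Compound 24 is deprotected first (HCl, MeOH), while C2 is still in its stable configuration, to the trans-(1R,2S) hexaphenol F4.
- Persilylation (TBSCl, imidazole, DMF) gives the trans hexa-TBS ether F5.
- KN(SiMe3)2 at −78 °C gives the potassium dienolate F6.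
- A pivalic acid quench as in step 15 gives the cis-(1R,2R) hexa-TBS ether F7.
- Et3N·3HF in THF at 0 °C releases 27 under nearly neutral conditions.

## Further compounds
F1 | step 14 | rac-2-{bis[2-methoxy-3,4-bis(methoxymethoxy)phenyl]methyl}-3-methylidene-1,4-bis[4-(methoxymethoxy)phenyl]butane-1,4-dione | C=C(C(=O)c1ccc(OCOC)cc1)C(C(=O)c1ccc(OCOC)cc1)C(c1ccc(OCOC)c(OCOC)c1OC)c1ccc(OCOC)c(OCOC)c1OC
F2 | step 14 | trans-(1S,2R) enantiomer of 24 | COc1c([C@H]2c3c(cc(OCOC)c(OCOC)c3OC)C=C(C(=O)c3ccc(OCOC)cc3)[C@@H]2C(=O)c2ccc(OCOC)cc2)ccc(OCOC)c1OCOC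
F3 | step 15 | trimethylsilyl dienol ether of 24 (C1 configuration unchanged, C2 planar) | COc1c([C@@H]2c3c(cc(OCOC)c(OCOC)c3OC)C=C(C(=O)c3ccc(OCOC)cc3)C2=C(O[Si](C)(C)C)c2ccc(OCOC)cc2)ccc(OCOC)c1OCOC
F4 | step 16 | trans-(1R,2S) hexaphenol (C2 epimer of 27) | COc1c([C@@H]2c3c(cc(O)c(O)c3OC)C=C(C(=O)c3ccc(O)cc3)[C@H]2C(=O)c2ccc(O)cc2)ccc(O)c1O
F5 | step 16 | trans-(1R,2S) hexa-TBS ether | COc1c([C@@H]2c3c(cc(O[Si](C)(C)C(C)(C)C)c(O[Si](C)(C)C(C)(C)C)c3OC)C=C(C(=O)c3ccc(O[Si](C)(C)C(C)(C)C)cc3)[C@H]2C(=O)c2ccc(O[Si](C)(C)C(C)(C)C)cc2)ccc(O[Si](C)(C)C(C)(C)C)c1O[Si](C)(C)C(C)(C)C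
F6 | step 16 | potassium dienolate of F5 | [K+].COc1c([C@@H]2c3c(cc(O[Si](C)(C)C(C)(C)C)c(O[Si](C)(C)C(C)(C)C)c3OC)C=C(C(=O)c3ccc(O[Si](C)(C)C(C)(C)C)cc3)C2=C([O-])c2ccc(O[Si](C)(C)C(C)(C)C)cc2)ccc(O[Si](C)(C)C(C)(C)C)c1O[Si](C)(C)C(C)(C)C
F7 | step 16 | cis-(1R,2R) hexa-TBS ether | COc1c([C@@H]2c3c(cc(O[Si](C)(C)C(C)(C)C)c(O[Si](C)(C)C(C)(C)C)c3OC)C=C(C(=O)c3ccc(O[Si](C)(C)C(C)(C)C)cc3)[C@@H]2C(=O)c2ccc(O[Si](C)(C)C(C)(C)C)cc2)ccc(O[Si](C)(C)C(C)(C)C)c1O[Si](C)(C)C(C)(C)C
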